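**Retrosynthetic overview**
1. Cut the C3 ester: Mitsunobu inversion of the syn allylic alcohol (Luche reduction of the exo-methylene enone) with an (S)-3-silyloxy-2,2-dimethylbutanoic acid made from ethyl (S)-3-hydroxybutanoate.
2. Exo-methylene enone from the 2-methyl-3-ketone by selenoxide elimination (C1 is a bridgehead, so only the methyl can eliminate).
3. Key disconnection, the C1–C6 cyclobutane bond: light-driven titanocene epoxide opening and 4-exo radical closure onto the carvone enone; the freed CH2OH then closes tetrahydrofuran and lactone onto the side-chain ketone.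
4. Epoxy keto ester from (R)-carvone by ene-type acylation with (R)-2-methylsuccinic anhydride, esterification and epoxidation.
5. Ring order: cyclohexenone (bought) → cyclobutane → tetrahydrofuran → γ-lactone.

Assumption: pinane-style locants are used for the bicyclic core (C2 carries the exocyclic carbon, C3 the oxygen, C6 is the spiro carbon, C7 the CH2 bridge); "syn" and "anti" refer to the C2–C4 bridge.

**Step 1**
Reactants: 1 (R)-2-methylsuccinic acid
Product: 2 (R)-2-methylsuccinic anhydride
Conditions: AcCl, reflux; distil
Reagents that add atoms: none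
Why: Dehydrative anhydride formation from a 1,4-diacid with acetyl chloride is routine and leaves the bought stereocentre untouched.

**Step 2**
Reactants: 3 (R)-(−)-carvone; 2 (R)-2-methylsuccinic anhydride
Product: 5 methyl (2R)-2-methyl-6-[(1R)-4-methyl-5-oxocyclohex-3-en-1-yl]-4-oxohept-6-enoate, via keto acid 4 (not isolated)
Conditions: EtAlCl2 (2.5 equiv), CH2Cl2, −30 → 0 °C; aq HCl work-up; then TMSCHN2, PhMe/MeOH, 0 °C
Reagents that add atoms: trimethylsilyldiazomethane, C[Si](C)(C)C=[N+]=[N-]
Why: Lewis-acid-promoted ene-type Friedel–Crafts acylation of the electron-rich 1,1-disubstituted alkene (the enone is inert) at the less hindered anhydride carbonyl gives the β,γ-unsaturated ketone with loss of a methyl proton, and diazoalkane esterification then caps the acid; no stereocentre is formed or touched.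

**Step 3**
Reactants: 5 methyl (2R)-2-methyl-6-[(1R)-4-methyl-5-oxocyclohex-3-en-1-yl]-4-oxohept-6-enoate
Product: 6 methyl (2R)-2-methyl-5-{2-[(1R)-4-methyl-5-oxocyclohex-3-en-1-yl]oxiran-2-yl}-4-oxopentanoate
Conditions: mCPBA, NaHCO3, CH2Cl2, 0 °C
Reagents that add atoms: 3-chloroperbenzoic acid, OOC(=O)c1cccc(Cl)c1
Why: Prilezhaev epoxidation selects the electron-rich 1,1-disubstituted alkene over the enone; the new oxirane centre forms about 1:1 and is erased in step 4.

**Step 4**
Reactants: 6 methyl (2R)-2-methyl-5-{2-[(1R)-4-methyl-5-oxocyclohex-3-en-1-yl]oxiran-2-yl}-4-oxopentanoate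
Product: 8 spiroketal lactone ketone (2-methyl-3-oxo core), via hydroxy diketone ester 7 (not isolated)
Conditions: Cp2TiCl2 (10 mol %), 4CzIPN (2 mol %), Hantzsch ester (1.5 equiv), THF, blue LEDs (450 nm), 25 °C; then CSA (20 mol %), PhMe, 60 °C
Reagents that add atoms: none
Why: Proposed new method: photoredox-generated trivalent titanocene (Cp2TiCl, kept at low steady-state concentration) opens the 2,2-disubstituted epoxide at its tertiary C–O bond to a β-titanoxy tertiary radical that closes 4-exo-trig onto the β-carbon of the cyclohexenone from the axial side chain, the enoyl radical being captured as a titanium enolate and protonated by the Hantzsch pyridinium, after which acid closes the hemiketal and the lactone with loss of methanol; the C1/C5 ring fusion is dictated by the carvone stereocentre through the one-atom tether, C6 is set by two-point binding of the tetravalent titanium alkoxide to the enone oxygen so that CH2O lies syn and the keto-ester arm anti, the ketal carbon equilibrates under acid to the isomer with the lactone oxygen pseudo-axial and the bought lactone methyl pseudo-equatorial (trans to the tetrahydrofuran oxygen), and C2 is inconsequential; the closest known reaction type is the ground-state titanocene reductive epoxide opening with radical 4-exo cyclisation onto unsaturated carbonyl compounds (Nugent–RajanBabu and Gansäuer chemistry), not yet run photocatalytically to build a bridged bicyclo[3.1.1]heptane with a quaternary centre.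

**Step 5**
Reactants: 8 spiroketal lactone ketone (2-methyl-3-oxo core)
Product: 10 spiroketal lactone exo-methylene enone, via phenylselenide 9 (not isolated)
Conditions: PhSeCl, EtOAc, 25 °C; then H2O2 (30 %), pyridine, CH2Cl2, 0 → 25 °C
Reagents that add atoms: none
Why: Acid-catalysed α-selenenylation at the more substituted enol carbon (C2) and selenoxide syn-elimination (Sharpless–Reich) can only eliminate towards the methyl group because C1 is a bridgehead, which removes the C2 centre and gives the exocyclic enone.

**Step 6**
Reactants: 10 spiroketal lactone exo-methylene enone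
Product: 11 syn allylic alcohol (C3–OH syn to C6)
Conditions: NaBH4, CeCl3·7H2O, MeOH/THF, −78 °C
Reagents that add atoms: none
Why: Luche 1,2-reduction delivers hydride to C3 from the face of the C7 methylene bridge, because the syn ring CH2O on C6 shields the other face, so the hydroxyl ends syn to C6.

**Step 7**
Reactants: 12 ethyl (S)-3-hydroxybutanoate
Product: 14 ethyl (3S)-3-hydroxy-2,2-dimethylbutanoate, via monomethyl ester 13 (not isolated)
Conditions: LiN(iPr)2 (2.2 equiv), THF, −50 → −20 °C, MeI; then LiN(iPr)2 (1.3 equiv), MeI, −50 → 0 °C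
Reagents that add atoms: iodomethane, CI
Why: Fráter–Seebach alkylation of the β-hydroxy ester dianion, run twice in one pot, builds the gem-dimethyl group without touching the bought carbinol centre.

**Step 8**
Reactants: 14 ethyl (3S)-3-hydroxy-2,2-dimethylbutanoate
Product: 16 (3S)-3-[(tert-butyldimethylsilyl)oxy]-2,2-dimethylbutanoic acid, via silyl ether ester 15 (not isolated)
Conditions: TBSOTf, 2,6-lutidine, CH2Cl2, 0 °C; then LiOH, THF/MeOH/H2O, 60 °C; HCl to pH 4
Reagents that add atoms: tert-butyldimethylsilyl trifluoromethanesulfonate, CC(C)(C)[Si](C)(C)OS(=O)(=O)C(F)(F)F; lithium hydroxide, [Li+].[OH-]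
Why: Silyl ether formation followed by saponification of the hindered ester are standard protecting-group and hydrolysis steps that do not affect the carbinol centre.

**Step 9**
Reactants: 11 syn allylic alcohol (C3–OH syn to C6); 16 (3S)-3-[(tert-butyldimethylsilyl)oxy]-2,2-dimethylbutanoic acid
Product: 17 silyl-protected target ester (C3–O anti to C6)
Conditions: PPh3, DIAD, THF/PhMe, 0 → 25 °C
Reagents that add atoms: none
Why: Mitsunobu esterification displaces the activated allylic alcohol by the carboxylate with SN2 inversion from the open C7-bridge face, setting the C3–O bond anti to C6 as in the target.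

**Step 10**
Reactants: 17 silyl-protected target ester (C3–O anti to C6)
Product: 18 target CNP0212779.5
Conditions: HF·pyridine, THF/pyridine, 0 → 25 °C
Reagents that add atoms: none
Why: Buffered fluoride desilylation removes the silyl ether without touching the two esters, the exocyclic alkene or the ketal.

**Compound list**
1 | (R)-2-methylsuccinic acid | OC(=O)C[C@@H](C)C(=O)O | starting material
2 | (R)-2-methylsuccinic anhydride, (3R)-3-methyloxolane-2,5-dione | C[C@@H]1CC(=O)OC1=O | intermediate
3 | (R)-(−)-carvone | CC1=CC[C@H](CC1=O)C(C)=C | starting material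
4 | keto acid, (2R)-2-methyl-6-[(1R)-4-methyl-5-oxocyclohex-3-en-1-yl]-4-oxohept-6-enoic acid (not isolated) | C=C(CC(=O)C[C@@H](C)C(=O)O)[C@@H]1CC=C(C)C(=O)C1 | intermediate
5 | methyl (2R)-2-methyl-6-[(1R)-4-methyl-5-oxocyclohex-3-en-1-yl]-4-oxohept-6-enoate | C=C(CC(=O)C[C@@H](C)C(=O)OC)[C@@H]1CC=C(C)C(=O)C1 | intermediate
6 | methyl (2R)-2-methyl-5-{2-[(1R)-4-methyl-5-oxocyclohex-3-en-1-yl]oxiran-2-yl}-4-oxopentanoate, both oxirane epimers | C1OC1(CC(=O)C[C@@H](C)C(=O)OC)[C@@H]2CC=C(C)C(=O)C2 | intermediate
7 | hydroxy diketone ester, methyl (2R)-5-[6-(hydroxymethyl)-2-methyl-3-oxobicyclo[3.1.1]heptan-6-yl]-2-methyl-4-oxopentanoate, CH2OH syn, keto-ester arm anti, drawn as the C2 epimer with methyl anti to C6 (not isolated) | C[C@H]1C(=O)C[C@H]2C[C@@H]1[C@]2(CO)CC(=O)C[C@@H](C)C(=O)OC | intermediate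
8 | spiroketal lactone ketone: 2-methyl-3-oxobicyclo[3.1.1]heptane spiro-fused at C6 to a tetrahydrofuran (ring CH2O syn, ring CH2C anti) whose ketal carbon is C5 of an (R)-3-methyl-γ-butyrolactone; lactone ring oxygen on the C1 face of the tetrahydrofuran, lactone methyl trans to the tetrahydrofuran oxygen, C2 methyl anti to C6 | C[C@H]1C(=O)C[C@H]2C[C@@H]1[C@@]21CO[C@@]2(C[C@@H](C)C(=O)O2)C1 | intermediate
9 | phenylselenide, 2-(phenylselanyl) derivative of 8 with selenium anti to C6 (not isolated) | C[C@]1([Se]c3ccccc3)C(=O)C[C@H]2C[C@@H]1[C@@]21CO[C@@]2(C[C@@H](C)C(=O)O2)C1 | intermediate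
10 | spiroketal lactone exo-methylene enone (2-methylidene-3-oxo core, otherwise as 8) | C=C1C(=O)C[C@H]2C[C@@H]1[C@@]21CO[C@@]2(C[C@@H](C)C(=O)O2)C1 | intermediate
11 | syn allylic alcohol (2-methylidene core, C3–OH syn to C6, otherwise as 8) | C=C1[C@H](O)C[C@H]2C[C@@H]1[C@@]21CO[C@@]2(C[C@@H](C)C(=O)O2)C1 | intermediate
12 | ethyl (S)-3-hydroxybutanoate | CCOC(=O)C[C@H](C)O | starting material
13 | monomethyl ester, ethyl (2S,3S)-3-hydroxy-2-methylbutanoate (not isolated) | CCOC(=O)[C@@H](C)[C@H](C)O | intermediate
14 | ethyl (3S)-3-hydroxy-2,2-dimethylbutanoate | CCOC(=O)C(C)(C)[C@H](C)O | intermediate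
15 | silyl ether ester, ethyl (3S)-3-[(tert-butyldimethylsilyl)oxy]-2,2-dimethylbutanoate (not isolated) | CCOC(=O)C(C)(C)[C@H](C)O[Si](C)(C)C(C)(C)C | intermediate
16 | (3S)-3-[(tert-butyldimethylsilyl)oxy]-2,2-dimethylbutanoic acid | OC(=O)C(C)(C)[C@H](C)O[Si](C)(C)C(C)(C)C | intermediate
17 | silyl-protected target ester (C3 ester anti to C6, side-chain hydroxyl as its tert-butyldimethylsilyl ether) | C=C1[C@@H](OC(=O)C(C)(C)[C@H](C)O[Si](C)(C)C(C)(C)C)C[C@H]2C[C@@H]1[C@@]21CO[C@@]2(C[C@@H](C)C(=O)O2)C1 | intermediate
18 | target CNP0212779.5 | C=C1[C@@H](OC(=O)C(C)(C)[C@H](C)O)C[C@H]2C[C@@H]1[C@@]21CO[C@@]2(C[C@@H](C)C(=O)O2)C1 | target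

**Step count**
Total: 10 steps. Longest linear sequence: 8 steps (1, 2, 3, 4, 5, 6, 9, 10), or 7 from carvone.

**Steps most likely to fail**

(a) Step 4, the proposed photocatalytic cyclisation. The closure builds a strained cyclobutane and must outrun reduction or deoxygenation of the tertiary radical, and the syn placement of CH2O at C6 rests on the titanium-to-enone binding model rather than on data for this substrate. The ketal ratio is also only thermodynamic; the minor ketal epimer can be re-equilibrated with CSA. Fallback with known chemistry: give up the catalytic light-driven cascade and use the ground-state stoichiometric reagent. It sets out from 6 and returns at 8. Cp2TiCl (2.2 equiv, made from Cp2TiCl2 and Mn dust in THF) is treated with 6 by slow addition at 25 °C, the established Nugent–RajanBabu reductive epoxide opening with radical 4-exo closure onto the enone. Compound 7 is isolated this time, its C6 epimers are separated on silica, and the syn-CH2OH epimer is closed to 8 with CSA in toluene in a separate step. This makes no new compound (none F0).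

(b) Step 9, the Mitsunobu inversion. The carboxylate is hindered (α-quaternary), and the exocyclic allylic system can leak by SN2' to the primary allylic ester. Fallback: install the C3 oxygen with the correct configuration by a Schenck ene reaction and esterify with retention. It sets out from 8 and returns at 17. Tf2O with 2,6-di-tert-butyl-4-methylpyridine in CH2Cl2 gives the more substituted enol triflate F1. Pd(OAc)2/PPh3, Bu3N and HCO2H in DMF reduce it to the 2-methyl-2-ene (α-pinene-type alkene) F2. Singlet oxygen (O2, tetraphenylporphyrin, visible light, CH2Cl2, then PPh3) attacks C3 from the face away from C6 and moves the double bond to the exocyclic position, as in the conversion of α-pinene into trans-pinocarveol, giving the anti allylic alcohol F3. Yamaguchi esterification of F3 with 16 (2,4,6-trichlorobenzoyl chloride, Et3N, DMAP, PhMe) gives 17.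

(c) Step 2, the ene-type acylation. Risks are the position of the new double bond (β,γ versus conjugated), acylation at the wrong anhydride carbonyl, and Lewis-acid damage to the enone. Fallback: fix the regiochemistry with an allylsilane. It sets out from 3 and returns at 4 (then TMSCHN2 to 5 as before). Ene-type allylic chlorination of 3 (Ca(OCl)2, CO2, CH2Cl2/H2O) gives (5R)-5-(3-chloroprop-1-en-2-yl)-2-methylcyclohex-2-en-1-one F4. Hexamethyldisilane with Pd(PPh3)4 converts the allylic chloride into (5R)-2-methyl-5-[3-(trimethylsilyl)prop-1-en-2-yl]cyclohex-2-en-1-one F5. TiCl4-mediated acylation of this allylsilane with 2 (CH2Cl2, −78 °C) occurs only at the γ-carbon with loss of silicon, which gives keto acid 4 with the double bond where it is needed.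

**Further compounds**
F0 | step 4 | none | none
F1 | step 9 | enol triflate, 2-methyl-3-(trifluoromethanesulfonyloxy)-2-ene analogue of 8 | CC1=C(OS(=O)(=O)C(F)(F)F)C[C@H]2C[C@@H]1[C@@]21CO[C@@]2(C[C@@H](C)C(=O)O2)C1
F2 | step 9 | 2-methyl-2-ene (α-pinene-type alkene) analogue of 8 | CC1=CC[C@H]2C[C@@H]1[C@@]21CO[C@@]2(C[C@@H](C)C(=O)O2)C1
F3 | step 9 | anti allylic alcohol, C3 epimer of 11 (C3–OH anti to C6) | C=C1[C@@H](O)C[C@H]2C[C@@H]1[C@@]21CO[C@@]2(C[C@@H](C)C(=O)O2)C1
F4 | step 2 | (5R)-5-(3-chloroprop-1-en-2-yl)-2-methylcyclohex-2-en-1-one | CC1=CC[C@H](CC1=O)C(=C)CCl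
F5 | step 2 | (5R)-2-methyl-5-[3-(trimethylsilyl)prop-1-en-2-yl]cyclohex-2-en-1-one | CC1=CC[C@H](CC1=O)C(=C)C[Si](C)(C)C
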